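Read the stall first.

| flask | substrate | partner | free catalyst | time |
|---|---|---|---|---|
| alder | 300 mM | 300 mM | 30.0 mM |  |
| maple | 300 mM | 300 mM | 45.0 mM |  |
| ash | 99.0 mM | 300 mM | 15.0 mM | 150 min |

| run | time / min | [target] / mM |
|---|---|---|
| alder run | 6.7 | 31.1 |
| alder run | 20 | 60.7 |
| alder run | 39 | 70.0 |
| alder run | 61 | 81.2 |
| alder run | 88 | 82.5 |
| alder run | 120 | 88.8 |
| alder run | 150 | 90.8 |
| maple run | 6.7 | 43.7 |
| maple run | 20 | 78.6 |
| maple run | 39 | 101.1 |
| maple run | 61 | 104.4 |
| maple run | 88 | 108.2 |
| maple run | 120 | 116.7 |
| maple run | 150 | 118.5 |

(scatter of a reading: 2 mM)

1. order of the initial rate in [free catalyst], near the charge of the alder run, the rate being that where two percent of its substrate are target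
2. target in the ash run at 150 min, as a share of the substrate charged
3. which of these the readings show (the product binds the second partner / nothing beyond the main steps / the product ties up the catalyst / the product speeds the reaction / the second partner is lost in pairs)

- Overall: substrate + partner -> target, with free catalyst as catalyst.
- Constant volume, constant temperature.
- "The second partner" is partner.
- An order is taken over about fifteen percent of the charge, up and down.

The alder run ends at 90.8 mM of target with 0.209 M of substrate unturned, so the first question is whether the slowing follows the target made or the clock. At nearly equal target, the maple run at 20 min (78.6 mM) makes about 1.18 mM/min, while the alder run at 61 min (81.2 mM) makes about 0.108 mM/min. These readings differ 10.9 times on 1.50 times the free catalyst, so the slowing follows the clock.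

What, then, does the clock remove? In the alder run, the natural log of substrate charged over substrate left, here called the turnover logarithm, gains 0.0396 from 20 min to 39 min and 0.0354 from 61 min to 120 min. Nearly equal gains for each near-doubling of time are the mark of a reagent going at the square of its own amount, so this reckoning takes partner to be lost in pairs.

What does that give the ash run? Its partner charge matches the alder run's, and this reckoning assumes, without proof, that partner follows the same course in both flasks and that the rate is proportional to substrate, so that substrate drops out of the logarithm. At 150 min the logarithms are 0.360 for alder and 0.503 for maple, which gives an order in free catalyst of 0.819. Scaled to the ash charge, the expected ash turnover logarithm is 0.204, or 18.5% of its substrate.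

The forecast, which speaks of “the log-time tail expected if partner decays second-order”, gives 0.85, 19% and "the second partner is lost in pairs".

The simulation gives 1.2, 20.4% and "the second partner is lost in pairs".

    2 free catalyst ⇌ catalyst dimer, settled at all times (338.0 /M)
    catalyst dimer + substrate + partner → target + catalyst dimer (6.540 /M²/min)
    2 partner → lost reagent (0.2238 /M/min)

The whole-run order 0.819 falls short of the early order 1.2; the early rates stand at 9.9 mM/min in the maple run and 6.0 mM/min in the alder run. The ash logarithm from the result is 0.228, against 0.204 reckoned. The simulated ash run without the loss of partner in pairs reaches 74.4%, a logarithm of 1.36, which is 5.99 times as large. That loss is the main reason for the ash stall, and it costs 54 percentage points of target.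

(The readings come from a simulation from invented constants.)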